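The target is epiafzelechin-(4β→8)-catechin. Everything rests on opening ring F of the lower catechin unit at C3–C4 and O1–C2: C4 is a benzylic CH2 ortho to the ring oxygen O1 on the phloroglucinol ring D, the retron of an ortho-quinone methide. A catalytic asymmetric oxa-[4+2] cycloaddition of this quinone methide with an (E)-styrylboronate forms the C3–C4 bond and closes ring F in one operation, translates the alkene geometry into the 2,3-trans stereocentres and leaves boron at C3 as a masked hydroxyl. The precursors are a simple salicyl alcohol and an alkenylboronate; the benzylated (−)-epiafzelechin C4 cation is then attached at C8 and hydrogenolysis finishes.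

Key step: step 4

Remark: the SMILES defines the target as (2R,3R)-epiafzelechin joined 4β→8 to (2R,3S)-catechin; (−)-epiafzelechin is bought as the natural product; in step 4 the catalyst enantiomer that gives the catechin sense of induction is used.

Step 1
Reactants: 1 3,5-bis(benzyloxy)phenol; 2 paraformaldehyde
Product: 3 4,6-bis(benzyloxy)-2-hydroxybenzaldehyde
Conditions: MgCl2, Et3N, (CH2O)n, MeCN, reflux
Reagents that add atoms: none
Why: Casnati–Skattebøl ortho-formylation, in which the magnesium phenoxide directs formaldehyde to an ortho carbon (the two are equivalent) and a second formaldehyde oxidises the benzylic alkoxide by hydride transfer, so the position between the two benzyloxy groups should stay free.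

Step 2
Reactants: 3 4,6-bis(benzyloxy)-2-hydroxybenzaldehyde
Product: 4 3,5-bis(benzyloxy)-2-(hydroxymethyl)phenol
Conditions: NaBH4, THF/EtOH, 0 °C; pH 7 buffer work-up, used at once
Reagents that add atoms: none
Why: Borohydride reduction of the aryl aldehyde, where low temperature and a neutral work-up should avoid over-reduction through the quinone methide and acid-induced self-condensation of the electron-rich salicyl alcohol.

Step 3
Reactants: 5 3,4-bis(benzyloxy)benzaldehyde; 6 bis(pinacolato)borylmethane
Product: 7 2-[(E)-2-[3,4-bis(benzyloxy)phenyl]ethenyl]-4,4,5,5-tetramethyl-1,3,2-dioxaborolane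
Conditions: lithium 2,2,6,6-tetramethylpiperidide (LiTMP), THF, 0 °C; then 5, −78 °C to rt
Reagents that add atoms: none
Why: Boron–Wittig olefination, in which lithiated 6 adds to the aldehyde and syn-elimination of lithium pinacolborate from the β-alkoxy bis-boronate should give the (E)-alkenylboronate.

Step 4
Reactants: 4 3,5-bis(benzyloxy)-2-(hydroxymethyl)phenol; 7 2-[(E)-2-[3,4-bis(benzyloxy)phenyl]ethenyl]-4,4,5,5-tetramethyl-1,3,2-dioxaborolane
Product: 9 2-[(2S,3S)-5,7-bis(benzyloxy)-2-[3,4-bis(benzyloxy)phenyl]-3,4-dihydro-2H-chromen-3-yl]-4,4,5,5-tetramethyl-1,3,2-dioxaborolane (2,3-trans; 3-boryl analogue of tetra-O-benzyl-(+)-catechin), via o-quinone methide 8 (not isolated)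
Conditions: 3,3'-bis(2,4,6-triisopropylphenyl)-1,1'-binaphthyl-2,2'-diyl N-triflylphosphoramide (5 mol%, enantiomer chosen for (2S,3S)-9), 7 (1.5 equiv), 4 Å MS, toluene/CH2Cl2, −40 to 0 °C, 4 added by syringe pump
Reagents that add atoms: none
Why: Proposed new method: the chiral Brønsted acid ionises 4 with loss of water to the hydrogen-bonded o-quinone methide 8, whose O1=C8a–C4a=C4H2 heterodiene (LUMO lowered by protonation at O1) is attacked by the HOMO of the electron-rich alkene 7 in an inverse-electron-demand oxa-Diels–Alder reaction; the closest known reaction type is the chiral phosphoric-acid- or N-triflylphosphoramide-catalysed [4+2] cycloaddition of o-quinone methides generated in situ from o-hydroxybenzyl alcohols with electron-rich styrenes, which has not been shown for a methide-unsubstituted quinone methide or a β-borylstyrene. Ring F is closed by a concerted, asynchronous [4+2] cycloaddition in which the C4–C3 bond (methide carbon to the boron-bearing alkene carbon) is formed ahead of the O1–C2 bond. Regiochemistry is secured by the 3,4-bis(benzyloxy)phenyl group, which puts the larger HOMO coefficient on the boron-bearing carbon and stabilises the developing positive charge at the benzylic C2 that O1 then captures, whereas the pinacol boronate is not a π-donor. C2 and C3 are set together: their trans relationship follows from suprafacial addition to the (E)-alkene, and their absolute configuration from the catalyst, which remains hydrogen-bonded at O1 (the atom that bonds to C2) and shields one face of the planar quinone methide with its 3,3'-aryl groups so that only one alkene face can approach in the endo mode. The step also needs chemoselectivity over self-condensation of 8 and over protodeboronation or deborylative opening to a 2-cinnamylphenol, which slow addition of 4 to an excess of 7 at low temperature, the stabilising 5,7-dialkoxy pattern of 8 and the tricoordinate, poorly leaving pinacol boronate should secure.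

Step 5
Reactants: 9 2-[(2S,3S)-5,7-bis(benzyloxy)-2-[3,4-bis(benzyloxy)phenyl]-3,4-dihydro-2H-chromen-3-yl]-4,4,5,5-tetramethyl-1,3,2-dioxaborolane
Product: 10 5,7,3',4'-tetra-O-benzyl-(+)-catechin, (2R,3S)-5,7-bis(benzyloxy)-2-[3,4-bis(benzyloxy)phenyl]chroman-3-ol
Conditions: 30% H2O2, 2 M NaOH, THF, 0 °C
Reagents that add atoms: hydrogen peroxide, OO
Why: Boronate oxidation, in which hydroperoxide adds to boron and C3 migrates from boron to oxygen with retention, so the 2,3-trans arrangement of 9 should become that of (+)-catechin while the benzyl ethers stay inert.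

Step 6
Reactants: 11 (−)-epiafzelechin, (2R,3R)-2-(4-hydroxyphenyl)chroman-3,5,7-triol
Product: 12 5,7,4'-tri-O-benzyl-(−)-epiafzelechin, (2R,3R)-5,7-bis(benzyloxy)-2-[4-(benzyloxy)phenyl]chroman-3-ol
Conditions: BnBr (3.3 equiv), K2CO3, DMF, 0 °C to rt
Reagents that add atoms: benzyl bromide, BrCc1ccccc1
Why: Williamson etherification of the three phenols under carbonate, which should leave the secondary 3-hydroxyl and both stereocentres untouched.

Step 7
Reactants: 12 5,7,4'-tri-O-benzyl-(−)-epiafzelechin
Product: 13 4β-(2-ethoxyethoxy)-5,7,4'-tri-O-benzyl-(−)-epiafzelechin (3,4-trans)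
Conditions: DDQ, 2-ethoxyethanol, CH2Cl2, rt
Reagents that add atoms: 2-ethoxyethanol, CCOCCO
Why: Oxidative benzylic C–H etherification, in which DDQ abstracts hydride from C4 (benzylic to the trioxygenated ring A) and the alcohol adds to the resulting quinone-methide-type cation from the β face, trans to the 3-hydroxyl.

Step 8
Reactants: 13 4β-(2-ethoxyethoxy)-5,7,4'-tri-O-benzyl-(−)-epiafzelechin; 10 5,7,3',4'-tetra-O-benzyl-(+)-catechin
Product: 14 hepta-O-benzyl epiafzelechin-(4β→8)-catechin (upper unit 5,7,4'-tri-O-benzyl, lower unit 5,7,3',4'-tetra-O-benzyl, both 3-hydroxyls free)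
Conditions: Me3SiOTf (0.1 equiv), 10 (3 equiv, surplus recovered), CH2Cl2, −78 °C; Et3N quench
Reagents that add atoms: none
Why: Friedel–Crafts alkylation, in which Lewis-acid ionisation of the C4 ether gives the benzylic cation and the most nucleophilic carbon of 10 (C8, between O1 and the 7-benzyloxy group) should attack from the β face, anti to the α-oriented 2-aryl and 3-hydroxyl groups, setting C4 as 4β (3,4-trans).

Step 9
Reactants: 14 hepta-O-benzyl epiafzelechin-(4β→8)-catechin
Product: 15 Gambiriin C, epiafzelechin-(4β→8)-catechin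
Conditions: H2 (1 atm), Pd(OH)2/C, THF/MeOH/H2O, rt
Reagents that add atoms: none
Why: Hydrogenolysis of the seven benzyl ethers under neutral conditions, which should leave the interflavan bond, the ring ethers and all five stereocentres intact.

Compound list
1 | 3,5-bis(benzyloxy)phenol | Oc1cc(OCc2ccccc2)cc(OCc2ccccc2)c1 | starting material
2 | paraformaldehyde (formaldehyde source, monomer drawn) | C=O | starting material
3 | 4,6-bis(benzyloxy)-2-hydroxybenzaldehyde | O=Cc1c(O)cc(OCc2ccccc2)cc1OCc1ccccc1 | intermediate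
4 | 3,5-bis(benzyloxy)-2-(hydroxymethyl)phenol | OCc1c(O)cc(OCc2ccccc2)cc1OCc1ccccc1 | intermediate
5 | 3,4-bis(benzyloxy)benzaldehyde | O=Cc1ccc(OCc2ccccc2)c(OCc2ccccc2)c1 | starting material
6 | bis(pinacolato)borylmethane, 2,2'-methylenebis(4,4,5,5-tetramethyl-1,3,2-dioxaborolane) | CC1(C)OB(CB2OC(C)(C)C(C)(C)O2)OC1(C)C | starting material
7 | 2-[(E)-2-[3,4-bis(benzyloxy)phenyl]ethenyl]-4,4,5,5-tetramethyl-1,3,2-dioxaborolane | CC1(C)OB(/C=C/c2ccc(OCc3ccccc3)c(OCc3ccccc3)c2)OC1(C)C | intermediate
8 | 3,5-bis(benzyloxy)-6-methylidenecyclohexa-2,4-dien-1-one (o-quinone methide, not isolated) | C=C1C(=O)C=C(OCc2ccccc2)C=C1OCc1ccccc1 | intermediate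
9 | 2-[(2S,3S)-5,7-bis(benzyloxy)-2-[3,4-bis(benzyloxy)phenyl]-3,4-dihydro-2H-chromen-3-yl]-4,4,5,5-tetramethyl-1,3,2-dioxaborolane (2,3-trans) | c1ccccc1COc1cc(OCc2ccccc2)c2c(c1)O[C@H](c1ccc(OCc3ccccc3)c(OCc3ccccc3)c1)[C@@H](B1OC(C)(C)C(C)(C)O1)C2 | intermediate
10 | 5,7,3',4'-tetra-O-benzyl-(+)-catechin, (2R,3S)-5,7-bis(benzyloxy)-2-[3,4-bis(benzyloxy)phenyl]chroman-3-ol | c1ccccc1COc1cc(OCc2ccccc2)c2c(c1)O[C@H](c1ccc(OCc3ccccc3)c(OCc3ccccc3)c1)[C@@H](O)C2 | intermediate
11 | (−)-epiafzelechin, (2R,3R)-2-(4-hydroxyphenyl)chroman-3,5,7-triol | Oc1ccc([C@H]2Oc3cc(O)cc(O)c3C[C@H]2O)cc1 | starting material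
12 | 5,7,4'-tri-O-benzyl-(−)-epiafzelechin, (2R,3R)-5,7-bis(benzyloxy)-2-[4-(benzyloxy)phenyl]chroman-3-ol | c1ccccc1COc1ccc([C@H]2Oc3cc(OCc4ccccc4)cc(OCc4ccccc4)c3C[C@H]2O)cc1 | intermediate
13 | 4β-(2-ethoxyethoxy)-5,7,4'-tri-O-benzyl-(−)-epiafzelechin (2-aryl α, 3-OH α, 4-alkoxy β) | c1ccccc1COc1ccc([C@H]2Oc3cc(OCc4ccccc4)cc(OCc4ccccc4)c3[C@H](OCCOCC)[C@H]2O)cc1 | intermediate
14 | hepta-O-benzyl epiafzelechin-(4β→8)-catechin | c1ccccc1COc1ccc([C@H]2Oc3cc(OCc4ccccc4)cc(OCc4ccccc4)c3[C@H](c3c(OCc4ccccc4)cc(OCc4ccccc4)c4c3O[C@H](c3ccc(OCc5ccccc5)c(OCc5ccccc5)c3)[C@@H](O)C4)[C@H]2O)cc1 | intermediate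
15 | Gambiriin C, epiafzelechin-(4β→8)-catechin | Oc1ccc([C@H]2Oc3cc(O)cc(O)c3[C@H](c3c(O)cc(O)c4c3O[C@H](c3ccc(O)c(O)c3)[C@@H](O)C4)[C@H]2O)cc1 | target

Total step count: 9. Longest linear sequence: 6 steps (steps 1, 2, 4, 5, 8, 9).

Steps most likely to fail

Step 4 (key step, proposed new method). The cycloaddition may suffer from insufficient discrimination between the two alkene faces on a quinone methide that has no substituent at the methide carbon, from self-condensation of the quinone methide outrunning the cycloaddition, or from loss of boron from the alkene by protodeboronation or deborylative ring opening. Partial enantiocontrol alone would be tolerable, since the minor enantiomer of 10 becomes a separable diastereomer after step 8. If the step fails outright, ring F is closed at the same C3–C4 bond by known reactions. From 3, Wittig methylenation (Ph3P=CH2, THF) should give 3,5-bis(benzyloxy)-2-vinylphenol F1. In parallel, from 5, Horner–Wadsworth–Emmons olefination (triethyl phosphonoacetate, NaH, THF) gives ethyl (E)-3-[3,4-bis(benzyloxy)phenyl]acrylate F2, reduction with i-Bu2AlH gives (E)-3-[3,4-bis(benzyloxy)phenyl]prop-2-en-1-ol F3, and methyl chloroformate/pyridine gives (E)-3-[3,4-bis(benzyloxy)phenyl]allyl methyl carbonate F4. Asymmetric allylic etherification of F4 with the phenoxide of F1 ([Ir(cod)Cl]2, BINOL-derived phosphoramidite ligand, enantiomer chosen for the (S)-ether) should give the branched ether 4-[(1S)-1-[3,5-bis(benzyloxy)-2-vinylphenoxy]prop-2-en-1-yl]-1,2-bis(benzyloxy)benzene F5, in which C2 already has its final arrangement. Ring-closing metathesis (second-generation Grubbs catalyst, CH2Cl2, 40 °C) joins the two vinyl groups into the C3=C4 bond of (2S)-5,7-bis(benzyloxy)-2-[3,4-bis(benzyloxy)phenyl]-2H-chromene F6. Hydroboration–oxidation (BH3·SMe2, THF; then H2O2, NaOH), with boron adding at C3 anti to the 2-aryl group, comes back to the route at 10, so that steps 2 to 5 are bypassed.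

Step 8. The cation from 13 may be intercepted by ring A of a second molecule of 13 (oligomerisation), and attack through C6 of 10 may compete with attack through C8. The fallback caps the electrophile with bromine. From 12, NBS (CH2Cl2, −78 °C) should give 8-bromo-5,7,4'-tri-O-benzyl-(−)-epiafzelechin F7. DDQ/2-ethoxyethanol gives 8-bromo-4β-(2-ethoxyethoxy)-5,7,4'-tri-O-benzyl-(−)-epiafzelechin F8, whose ring A is blocked at its reactive carbon. Coupling with one equivalent of 10 (Yb(OTf)3 or Me3SiOTf, CH2Cl2) gives the 8-bromo hepta-O-benzyl dimer F9. Hydrogenolysis over Pd(OH)2/C with H2 and Et3N removes bromine together with the benzyl groups and comes back to the route at 15.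

Step 2. Reduction may run on to the methyl arene through the quinone methide, and the electron-rich salicyl alcohol may condense with itself during isolation. The fallback avoids the aldehyde and the hydride altogether. From 1 and 2, ortho-hydroxymethylation templated by phenylboronic acid (PhB(OH)2, cat. propionic acid, toluene, water removal) should give the bench-stable 5,7-bis(benzyloxy)-2-phenyl-4H-1,3,2-benzodioxaborine F10. Oxidative cleavage of the boronate (H2O2, THF/H2O, rt) immediately before the cycloaddition releases the salicyl alcohol and comes back to the route at 4.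

Further compounds
F1 | step 4 | 3,5-bis(benzyloxy)-2-vinylphenol | C=Cc1c(O)cc(OCc2ccccc2)cc1OCc1ccccc1
F2 | step 4 | ethyl (E)-3-[3,4-bis(benzyloxy)phenyl]acrylate | CCOC(=O)/C=C/c1ccc(OCc2ccccc2)c(OCc2ccccc2)c1
F3 | step 4 | (E)-3-[3,4-bis(benzyloxy)phenyl]prop-2-en-1-ol | OC/C=C/c1ccc(OCc2ccccc2)c(OCc2ccccc2)c1
F4 | step 4 | (E)-3-[3,4-bis(benzyloxy)phenyl]allyl methyl carbonate | COC(=O)OC/C=C/c1ccc(OCc2ccccc2)c(OCc2ccccc2)c1
F5 | step 4 | 4-[(1S)-1-[3,5-bis(benzyloxy)-2-vinylphenoxy]prop-2-en-1-yl]-1,2-bis(benzyloxy)benzene | C=Cc1c(O[C@H](c2ccc(OCc3ccccc3)c(OCc3ccccc3)c2)C=C)cc(OCc2ccccc2)cc1OCc1ccccc1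
F6 | step 4 | (2S)-5,7-bis(benzyloxy)-2-[3,4-bis(benzyloxy)phenyl]-2H-chromene | c1ccccc1COc1cc(OCc2ccccc2)c2c(c1)O[C@H](c1ccc(OCc3ccccc3)c(OCc3ccccc3)c1)C=C2
F7 | step 8 | 8-bromo-5,7,4'-tri-O-benzyl-(−)-epiafzelechin | c1ccccc1COc1ccc([C@H]2Oc3c(Br)c(OCc4ccccc4)cc(OCc4ccccc4)c3C[C@H]2O)cc1
F8 | step 8 | 8-bromo-4β-(2-ethoxyethoxy)-5,7,4'-tri-O-benzyl-(−)-epiafzelechin | c1ccccc1COc1ccc([C@H]2Oc3c(Br)c(OCc4ccccc4)cc(OCc4ccccc4)c3[C@H](OCCOCC)[C@H]2O)cc1
F9 | step 8 | 8-bromo hepta-O-benzyl epiafzelechin-(4β→8)-catechin (bromine on ring A of the upper unit) | c1ccccc1COc1ccc([C@H]2Oc3c(Br)c(OCc4ccccc4)cc(OCc4ccccc4)c3[C@H](c3c(OCc4ccccc4)cc(OCc4ccccc4)c4c3O[C@H](c3ccc(OCc5ccccc5)c(OCc5ccccc5)c3)[C@@H](O)C4)[C@H]2O)cc1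
F10 | step 2 | 5,7-bis(benzyloxy)-2-phenyl-4H-1,3,2-benzodioxaborine | B1(c2ccccc2)OCc2c(OCc3ccccc3)cc(OCc3ccccc3)cc2O1
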